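**Retrosynthetic overview**

Locants: ring A = C1–C5 + C10 (C4 carries the exocyclic CH2, C5 is the fusion CH, C10 the fusion C–CH3); ring B = C5–C10 (C8 is CH–CH3, C9 carries CH3 and the C11 methylene that bears the quinone); C1'–C6' = quinone ring, C1' bonded to C11.
Feature used: in the C8/C9/C10 triad the three methyl groups lie on one face and C11 on the other, on the side of ring B where C1 leaves C10; an (E)-2-methylbut-2-enoyl unit gives this pattern if its carboxyl carbon becomes C11 and is held by an oxygen on C1 during a cycloaddition.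
Late disconnections: quinone ⇐ 2,3,5,6-tetramethoxyphenyl group; C4=CH2 ⇐ C4 ketone ⇐ SeO2 oxidation beside C5=C6; C11–aryl ⇐ aryllithium + C11 aldehyde, then deoxygenation; C5–H ⇐ C11–OH-directed hydrogenation; C1–O removed by radical deoxygenation.
Key disconnection: C9–C10 and C7–C8, by intramolecular Diels–Alder reaction of the (S)-2-methyl-3-vinylcyclohex-2-enyl tiglate, itself made from 2-methylcyclohexane-1,3-dione by triflation, vinyl coupling, CBS reduction and esterification.
Ring order: ring A is bought, ring B and a C1–O–C11 γ-lactone close together in the key step, and the quinone ring is attached last as an arene.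

Key step: step 5

Remark on the chemistry: α is the face of ring B that carries C11 (and later the C5 hydrogen), β the face of the C8, C9 and C10 methyls; in ester 7 the cyclohexenyl carbons 1, 2, 3 are C1, C10, C5, the vinyl carbons are C6 and C7, and the acid carbons 1, 2, 3 are C11, C9, C8; the C4 carbinol of step 10 is drawn as the expected β epimer, and since C4 becomes sp2 in step 19 either epimer would serve.

**Route**

Step 1
Reactants: 1 2-methylcyclohexane-1,3-dione
Product: 2 2-methyl-3-oxocyclohex-1-en-1-yl trifluoromethanesulfonate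
Conditions: Tf2O, pyridine, CH2Cl2, −78 to 0 °C
Reagents that add atoms: trifluoromethanesulfonic anhydride, O=S(=O)(OS(=O)(=O)C(F)(F)F)C(F)(F)F
Why: O-sulfonylation of the enol form of a cyclic 1,3-dione (vinylogous triflate formation) is routine and creates no stereocenter.

Step 2
Reactants: 2 2-methyl-3-oxocyclohex-1-en-1-yl trifluoromethanesulfonate; 3 4,4,5,5-tetramethyl-2-vinyl-1,3,2-dioxaborolane (vinylboronic acid pinacol ester)
Product: 4 2-methyl-3-vinylcyclohex-2-en-1-one
Conditions: PdCl2(dppf) (3 mol%), K2CO3, 1,4-dioxane/H2O, 80 °C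
Reagents that add atoms: none
Why: Suzuki–Miyaura coupling of an electron-poor alkenyl triflate with a vinylboronate should give the cross-conjugated dienone, which brings in C6 and C7 and is used at once because such dienones dimerise on standing.

Step 3
Reactants: 4 2-methyl-3-vinylcyclohex-2-en-1-one
Product: 5 (S)-2-methyl-3-vinylcyclohex-2-en-1-ol
Conditions: (R)-Me-CBS oxazaborolidine [(R)-1-methyl-3,3-diphenyltetrahydro-1H,3H-pyrrolo[1,2-c][1,3,2]oxazaborole] (20 mol%), catecholborane, PhMe, −78 °C
Reagents that add atoms: none
Why: Corey–Bakshi–Shibata reduction, in which the catalyst tells the methyl-bearing alkenyl carbon (large) from the ring CH2 (small), so that the (R)-catalyst should deliver hydride to the carbonyl face giving the (S)-carbinol (C1), while catecholborane at −78 °C reduces only C=O and leaves the vinyl group alone.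

Step 4
Reactants: 5 (S)-2-methyl-3-vinylcyclohex-2-en-1-ol; 6 tiglic acid
Product: 7 (S)-2-methyl-3-vinylcyclohex-2-en-1-yl (E)-2-methylbut-2-enoate
Conditions: DCC, DMAP (20 mol%), CH2Cl2, 0 °C to rt
Reagents that add atoms: none
Why: Steglich esterification acylates the hindered allylic alcohol under neutral conditions that neither ionise the dienylic C1–O bond nor isomerise the (E)-enoate, so C1 keeps its configuration.

Step 5
Reactants: 7 (S)-2-methyl-3-vinylcyclohex-2-en-1-yl (E)-2-methylbut-2-enoate
Product: 8 tricyclic lactone (γ-lactone C1–O–C11(=O) cis-fused on C1–C10 and on C9–C10; C5=C6 alkene; C8, C9 and C10 methyls β; C1–O and C11 α)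
Conditions: PhMe (0.01 M), BHT (10 mol%), base-washed sealed tube, 185 °C
Reagents that add atoms: none
Why: Proposed new method: a thermal, concerted and suprafacial [4+2] cycloaddition (type 1 intramolecular Diels–Alder) in which the semicyclic diene C10=C5–C6=C7 adds to the tiglate C8=C9 bond to form C9–C10 and C7–C8, the closest known reaction type being the ester-tethered intramolecular Diels–Alder reaction of dienyl acrylates and of 3-vinylcyclohex-2-enyl alkynoates to fused γ-lactones, whereas a trisubstituted enoate closing onto a fully substituted diene terminus to give two adjacent quaternary carbons has not been shown. Ring B closes as the six-membered cycloadduct ring through both new bonds, and the γ-lactone closes as a five-membered ring through the C9–C10 bond alone, its other members C1, O and C11 being the tether. C10 is set by the C1 carbinol because the three-atom tether can reach only the diene face syn to the C1–O bond; C9 is set by the tether-endo transition state, favoured because A(1,2) strain with the C10 methyl keeps the C1–O bond pseudoaxial and so points the acyl group under the diene, which makes the lactone cis-fused and the C9 and C10 methyls cis; C8 is set by the (E) geometry of the enoate, which is carried suprafacially into a cis C8/C9 dimethyl pair. The step needs diene-face selectivity, endo selectivity and enough rate: the first two are secured by the short tether from the (S)-carbinol, and the rate is helped by intramolecularity, by high dilution with a radical inhibitor against polymerisation and by a temperature kept below the range where [1,5]-hydrogen shift of the (Z)-methyl diene or loss of the dienylic ester would take over.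

Step 6
Reactants: 8 tricyclic lactone
Product: 9 diol (C1 α-OH; hydroxymethyl C11 on C9; C5=C6)
Conditions: LiAlH4, THF, 0 °C to reflux
Reagents that add atoms: none
Why: Hydride reduction of the γ-lactone gives the 1,4-diol without touching the isolated alkene or any stereocenter.

Step 7
Reactants: 9 diol
Product: 10 C11 pivalate of the diol (C1 α-OH free)
Conditions: PivCl (1.1 equiv), pyridine, DMAP (5 mol%), CH2Cl2, 0 °C
Reagents that add atoms: pivaloyl chloride, CC(C)(C)C(Cl)=O
Why: Selective acylation, the primary C11 hydroxyl reacting before the secondary C1 hydroxyl that is shielded by the quaternary C10.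

Step 8
Reactants: 10 C11 pivalate
Product: 11 C1 O-(imidazol-1-ylcarbonothioyl) derivative of 10
Conditions: 1,1'-thiocarbonyldiimidazole, DMAP, PhMe, 90 °C
Reagents that add atoms: 1,1'-thiocarbonyldiimidazole, S=C(n1ccnc1)n1ccnc1
Why: Thioacylation of the hindered secondary alcohol (first stage of a Barton–McCombie deoxygenation) runs without strong base, so the pivalate cannot migrate.

Step 9
Reactants: 11 C1 thiocarbonyl derivative
Product: 12 C1-deoxy pivalate (octalin with C5=C6 and CH2OPiv on C9)
Conditions: n-Bu3SnH, AIBN (20 mol%), PhMe, 110 °C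
Reagents that add atoms: none
Why: Barton–McCombie radical deoxygenation removes the C1 oxygen once it has served as tether anchor, the secondary C1 radical being reduced by the stannane while its possible 3-exo addition to C5=C6 is reversible.

Step 10
Reactants: 12 C1-deoxy pivalate
Product: 13 C4 β-hydroxy derivative of 12 (allylic alcohol, C5=C6 kept)
Conditions: SeO2 (0.5 equiv), t-BuOOH (3 equiv), CH2Cl2, rt
Reagents that add atoms: tert-butyl hydroperoxide, CC(C)(C)OO; selenium dioxide, O=[Se]=O (passes the oxygen on)
Why: Riley allylic oxidation (ene reaction at C6 with loss of an axial C4 hydrogen, then [2,3]-sigmatropic shift) oxidises the ring CH2 attached to the more substituted alkene carbon, as in the 4β-hydroxylation of steroidal 5-enes, so the C4 β-carbinol is expected and C5=C6 is kept.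

Step 11
Reactants: 13 C4 allylic alcohol
Product: 14 C4 tert-butyldimethylsilyl ether of 13
Conditions: TBSOTf, 2,6-lutidine, CH2Cl2, −78 to 0 °C
Reagents that add atoms: tert-butyldimethylsilyl trifluoromethanesulfonate, CC(C)(C)[Si](C)(C)OS(=O)(=O)C(F)(F)F
Why: Silylation with a silyl triflate masks the hindered C4 oxygen as a bulky ether that cannot bind iridium and so cannot steer the hydrogenation of step 13 to the β face.

Step 12
Reactants: 14 C4 silyl ether pivalate
Product: 15 C11 alcohol with C4 OTBS (C5=C6)
Conditions: i-Bu2AlH, CH2Cl2, −78 to 0 °C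
Reagents that add atoms: none
Why: Reductive cleavage of the pivalate ester frees the C11 hydroxyl and leaves the silyl ether and the alkene untouched.

Step 13
Reactants: 15 C11 alcohol with C5=C6
Product: 16 trans-decalin C11 alcohol (C5 α-H) with C4 OTBS
Conditions: [Ir(cod)(PCy3)(py)]PF6 (10 mol%), H2 (1 atm), CH2Cl2, rt
Reagents that add atoms: none
Why: Hydroxyl-directed hydrogenation with a cationic iridium catalyst, in which the C11 hydroxyl on the α face binds the metal and hands H2 to the α face of the hindered trisubstituted C5=C6 bond, so that C5–H ends trans to the C10 methyl (trans-decalin).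

Step 14
Reactants: 16 trans-decalin C11 alcohol
Product: 17 C11 aldehyde
Conditions: Dess–Martin periodinane, NaHCO3, CH2Cl2, rt
Reagents that add atoms: none
Why: Dess–Martin oxidation of the neopentyl primary alcohol gives an aldehyde on the quaternary C9 that has no α-hydrogen and therefore cannot epimerise or enolise.

Step 15
Reactants: 17 C11 aldehyde; 18 1,2,4,5-tetramethoxybenzene
Product: 20 C11 (2,3,5,6-tetramethoxyphenyl)carbinol (both C11 epimers), via (2,3,5,6-tetramethoxyphenyl)lithium 19 (not isolated)
Conditions: 18, n-BuLi, THF, 0 °C; then 17, −78 to 0 °C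
Reagents that add atoms: none
Why: Lithiation of the arene between two methoxy groups (directed ortho-metalation) and 1,2-addition of the aryllithium to the non-enolisable aldehyde form the C11–aryl bond, the configuration of the new carbinol centre being irrelevant because it is removed in step 17.

Step 16
Reactants: 20 C11 aryl carbinol
Product: 23 O-alkyl S-methyl dithiocarbonate (xanthate) of 20, via sodium alkoxide 21 (not isolated), via sodium dithiocarbonate 22 (not isolated)
Conditions: NaH, THF, 0 °C; CS2; then MeI, rt
Reagents that add atoms: carbon disulfide, S=C=S; iodomethane, CI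
Why: Xanthate formation from the alkoxide is the first stage of a Barton–McCombie deoxygenation and is safe here because the quaternary C9 offers no β-hydrogen for a Chugaev elimination.

Step 17
Reactants: 23 xanthate
Product: 24 C11-methylene tetramethoxyarene with C4 OTBS
Conditions: n-Bu3SnH, AIBN (20 mol%), PhMe, 110 °C
Reagents that add atoms: none
Why: Barton–McCombie deoxygenation through a benzylic radical gives the C11 methylene without a cationic intermediate, which avoids the Wagner–Meerwein shifts that an ionic reduction next to the quaternary C9 would invite.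

Step 18
Reactants: 24 C4 silyl ether
Product: 25 C4 alcohol
Conditions: n-Bu4NF, THF, 50 °C
Reagents that add atoms: none
Why: Fluoride-induced desilylation frees the C4 alcohol without affecting the aryl ethers or any stereocenter.

Step 19
Reactants: 25 C4 alcohol
Product: 26 C4 ketone (C5 α-H)
Conditions: Dess–Martin periodinane, NaHCO3, CH2Cl2, 0 °C to rt
Reagents that add atoms: none
Why: Buffered Dess–Martin oxidation gives the C4 ketone under conditions too mild to enolise toward C5, and the ketone is carried on crude so that the C5 centre has no occasion to equilibrate.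

Step 20
Reactants: 26 C4 ketone
Product: 27 exocyclic-methylene tetramethoxyarene
Conditions: Zn, CH2Br2, TiCl4, THF/CH2Cl2, 0 °C to rt
Reagents that add atoms: dibromomethane, BrCBr
Why: Takai–Lombardo methylenation uses a non-basic zinc–titanium methylene reagent known to convert hindered, enolisable ketones into 1,1-disubstituted alkenes without epimerising the α-carbon, so C5 should keep its configuration.

Step 21
Reactants: 27 exocyclic-methylene tetramethoxyarene
Product: 28 2,5-dimethoxyquinone (methoxy groups on C2' and C5')
Conditions: (NH4)2Ce(NO3)6, MeCN/H2O, 0 °C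
Reagents that add atoms: water, O
Why: Oxidative demethylation of a para-dimethoxyarene to the quinone, either para pair of methoxy groups giving the same 2,5-dimethoxyquinone because of the symmetry of the aryl ring, with the carbonyl oxygens coming from water.

Step 22
Reactants: 28 2,5-dimethoxyquinone
Product: 29 2,5-dihydroxyquinone
Conditions: KOH, MeOH/H2O, 60 °C; then cold 1 M HCl to pH 3
Reagents that add atoms: potassium hydroxide, [K+].[OH-]
Why: Addition–elimination of hydroxide at both vinylogous methyl esters gives the dihydroxyquinone, which avoids having to tell the two methoxy groups apart in a hydrolysis.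

Step 23
Reactants: 29 2,5-dihydroxyquinone
Product: 30 CNP0109104.1 (target)
Conditions: Me3SiCHN2 (1.05 equiv), MeOH/PhMe, 0 °C
Reagents that add atoms: trimethylsilyldiazomethane, C[Si](C)(C)C=[N+]=[N-]
Why: Diazoalkane O-methylation of a vinylogous acid occurs at the more acidic and less hindered O–C–CH–C–O unit around C4' and not at the unit whose oxygens flank the C11-bearing C1', so the hydroxyl next to C11 stays free, and the acid-free conditions spare the exocyclic alkene.

**Compound list**

1 | 2-methylcyclohexane-1,3-dione | CC1C(=O)CCCC1=O | starting material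
2 | 2-methyl-3-oxocyclohex-1-en-1-yl trifluoromethanesulfonate | CC1=C(OS(=O)(=O)C(F)(F)F)CCCC1=O | intermediate
3 | 4,4,5,5-tetramethyl-2-vinyl-1,3,2-dioxaborolane | C=CB1OC(C)(C)C(C)(C)O1 | starting material
4 | 2-methyl-3-vinylcyclohex-2-en-1-one | CC1=C(C=C)CCCC1=O | intermediate
5 | (S)-2-methyl-3-vinylcyclohex-2-en-1-ol | O[C@H]1CCCC(C=C)=C1C | intermediate
6 | tiglic acid, (E)-2-methylbut-2-enoic acid | C/C=C(\C)C(=O)O | starting material
7 | (S)-2-methyl-3-vinylcyclohex-2-en-1-yl (E)-2-methylbut-2-enoate | C/C=C(\C)C(=O)O[C@H]1CCCC(C=C)=C1C | intermediate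
8 | tricyclic lactone: C1–O–C11(=O) γ-lactone, C5=C6, methyls on C8, C9, C10 β, C1–O and C11 α | C[C@H]1CC=C2CCC[C@@H]3OC(=O)[C@@]1(C)[C@]23C | intermediate
9 | diol: C1 α-OH, C9 hydroxymethyl (C11), C5=C6 | C[C@H]1CC=C2CCC[C@H](O)[C@]2(C)[C@]1(C)CO | intermediate
10 | C11 pivalate of 9 | C[C@H]1CC=C2CCC[C@H](O)[C@]2(C)[C@]1(C)COC(=O)C(C)(C)C | intermediate
11 | C1 O-(imidazol-1-ylcarbonothioyl) derivative of 10 | C[C@H]1CC=C2CCC[C@H](OC(=S)n3ccnc3)[C@]2(C)[C@]1(C)COC(=O)C(C)(C)C | intermediate
12 | C1-deoxy pivalate, C5=C6 | C[C@H]1CC=C2CCCC[C@]2(C)[C@]1(C)COC(=O)C(C)(C)C | intermediate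
13 | C4 β-hydroxy pivalate, C5=C6 | C[C@H]1CC=C2[C@@H](O)CCC[C@]2(C)[C@]1(C)COC(=O)C(C)(C)C | intermediate
14 | C4 β-OTBS pivalate, C5=C6 | C[C@H]1CC=C2[C@@H](O[Si](C)(C)C(C)(C)C)CCC[C@]2(C)[C@]1(C)COC(=O)C(C)(C)C | intermediate
15 | C11 alcohol, C4 β-OTBS, C5=C6 | C[C@H]1CC=C2[C@@H](O[Si](C)(C)C(C)(C)C)CCC[C@]2(C)[C@]1(C)CO | intermediate
16 | trans-decalin C11 alcohol (C5 α-H), C4 β-OTBS | C[C@H]1CC[C@H]2[C@@H](O[Si](C)(C)C(C)(C)C)CCC[C@]2(C)[C@]1(C)CO | intermediate
17 | C11 aldehyde, C4 β-OTBS | C[C@H]1CC[C@H]2[C@@H](O[Si](C)(C)C(C)(C)C)CCC[C@]2(C)[C@]1(C)C=O | intermediate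
18 | 1,2,4,5-tetramethoxybenzene | COc1cc(OC)c(OC)cc1OC | starting material
19 | (2,3,5,6-tetramethoxyphenyl)lithium | [Li]c1c(OC)c(OC)cc(OC)c1OC | intermediate
20 | C11 (2,3,5,6-tetramethoxyphenyl)carbinol, both C11 epimers, C4 β-OTBS | C[C@H]1CC[C@H]2[C@@H](O[Si](C)(C)C(C)(C)C)CCC[C@]2(C)[C@]1(C)C(O)c1c(OC)c(OC)cc(OC)c1OC | intermediate
21 | sodium alkoxide of 20 | C[C@H]1CC[C@H]2[C@@H](O[Si](C)(C)C(C)(C)C)CCC[C@]2(C)[C@]1(C)C([O-])c1c(OC)c(OC)cc(OC)c1OC.[Na+] | intermediate
22 | sodium O-alkyl dithiocarbonate of 20 | C[C@H]1CC[C@H]2[C@@H](O[Si](C)(C)C(C)(C)C)CCC[C@]2(C)[C@]1(C)C(OC(=S)[S-])c1c(OC)c(OC)cc(OC)c1OC.[Na+] | intermediate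
23 | O-alkyl S-methyl dithiocarbonate (xanthate) of 20 | C[C@H]1CC[C@H]2[C@@H](O[Si](C)(C)C(C)(C)C)CCC[C@]2(C)[C@]1(C)C(OC(=S)SC)c1c(OC)c(OC)cc(OC)c1OC | intermediate
24 | C11-methylene tetramethoxyarene, C4 β-OTBS | C[C@H]1CC[C@H]2[C@@H](O[Si](C)(C)C(C)(C)C)CCC[C@]2(C)[C@]1(C)Cc1c(OC)c(OC)cc(OC)c1OC | intermediate
25 | C4 β-alcohol of the tetramethoxyarene | C[C@H]1CC[C@H]2[C@@H](O)CCC[C@]2(C)[C@]1(C)Cc1c(OC)c(OC)cc(OC)c1OC | intermediate
26 | C4 ketone of the tetramethoxyarene (C5 α-H) | C[C@H]1CC[C@H]2C(=O)CCC[C@]2(C)[C@]1(C)Cc1c(OC)c(OC)cc(OC)c1OC | intermediate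
27 | exocyclic-methylene tetramethoxyarene | C=C1CCC[C@@]2(C)[C@H]1CC[C@H](C)[C@@]2(C)Cc1c(OC)c(OC)cc(OC)c1OC | intermediate
28 | 2,5-dimethoxy-3-(C11-linked decalinylmethyl)-1,4-benzoquinone | C=C1CCC[C@@]2(C)[C@H]1CC[C@H](C)[C@@]2(C)CC1=C(OC)C(=O)C=C(OC)C1=O | intermediate
29 | 2,5-dihydroxy-3-(C11-linked decalinylmethyl)-1,4-benzoquinone | C=C1CCC[C@@]2(C)[C@H]1CC[C@H](C)[C@@]2(C)CC1=C(O)C(=O)C=C(O)C1=O | intermediate
30 | 2-hydroxy-5-methoxy-3-{[(1R,2S,4aS,8aS)-1,2,8a-trimethyl-5-methylidenedecahydronaphthalen-1-yl]methyl}cyclohexa-2,5-diene-1,4-dione (CNP0109104.1) | C=C1CCC[C@@]2(C)[C@H]1CC[C@H](C)[C@@]2(C)CC1=C(O)C(=O)C=C(OC)C1=O | target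

**Step count and risks**

Total steps: 23. Longest linear sequence: 23 steps (1 to 30); compounds 3, 6 and 18 are bought and enter at steps 2, 4 and 15.

Steps most likely to fail:

1. Step 5 (proposed new method). The cycloaddition may be too slow at the hindered termini, so that [1,5]-hydrogen shift of the diene, loss of the dienylic ester or polymerisation wins, or part of the material may react through the tether-exo mode. The fallback keeps the ester tether but uses a fumarate-type, doubly activated dienophile; it sets out from dienol 5 and comes back at diol 9. Mesaconic acid is mono-esterified with allyl alcohol (cat. TsOH, PhMe, reflux, partial conversion) at its less hindered carboxyl to give mesaconic acid 4-allyl ester F1. Steglich coupling of F1 with 5 (DCC, DMAP) gives the mixed mesaconate diester F2. Dienyl fumarates cyclise at much lower temperature than simple enoates, so heating F2 in toluene at about 110–130 °C should give the lactone allyl ester F3 through the same tether-endo geometry, with the C8 ester cis to the C9 methyl. Pd(PPh3)4 and morpholine free the lactone acid F4. Mixed-anhydride reduction (i-BuOCOCl, N-methylmorpholine; then NaBH4) gives the primary alcohol F5, and MsCl/Et3N gives the mesylate F6. LiEt3BH (excess, THF, reflux) then turns CH2OMs into the C8 methyl and opens the lactone reductively to 9.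

2. Step 13. Hydrogen may be delivered to the wrong face, or the catalyst may fail to engage the hindered trisubstituted alkene. The fallback replaces hydroxyl direction by hydrogen-atom transfer; it sets out from pivalate 14 and comes back at 16. Treatment with Mn(dpm)3 [tris(2,2,6,6-tetramethylheptane-3,5-dionato)manganese] (10 mol%), PhSiH3 and t-BuOOH in i-PrOH at rt generates the tertiary C5 radical, which should take up hydrogen axially on the face away from the C10 methyl and the C4 silyloxy group to give the saturated trans-fused pivalate F7. i-Bu2AlH then frees the C11 alcohol 16.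

3. Step 20. The C5 centre may epimerise through a metal enolate of the C4 ketone, or methylenation of the hindered carbonyl may stall. The fallback is a two-stage Peterson olefination; it sets out from ketone 26 and comes back at 27. Me3SiCH2Li with CeCl3 (THF, −78 °C), an organocerium reagent that adds to enolisable ketones without deprotonating them, gives the β-hydroxysilane F8. KH (THF, rt) then effects syn-elimination to 27.

**Further compounds**

F1 | step 5 | mesaconic acid 4-allyl ester, (E)-2-methyl-4-oxo-4-(prop-2-en-1-yloxy)but-2-enoic acid | C/C(=C\C(=O)OCC=C)C(=O)O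
F2 | step 5 | 4-allyl 1-[(S)-2-methyl-3-vinylcyclohex-2-en-1-yl] mesaconate | C/C(=C\C(=O)OCC=C)C(=O)O[C@H]1CCCC(C=C)=C1C
F3 | step 5 | tricyclic lactone with allyl ester on C8 (β) in place of the C8 methyl | C=CCOC(=O)[C@H]1CC=C2CCC[C@@H]3OC(=O)[C@@]1(C)[C@]23C
F4 | step 5 | tricyclic lactone C8 carboxylic acid | OC(=O)[C@H]1CC=C2CCC[C@@H]3OC(=O)[C@@]1(C)[C@]23C
F5 | step 5 | tricyclic lactone C8 hydroxymethyl compound | OC[C@H]1CC=C2CCC[C@@H]3OC(=O)[C@@]1(C)[C@]23C
F6 | step 5 | tricyclic lactone C8 (methanesulfonyloxy)methyl compound | CS(=O)(=O)OC[C@H]1CC=C2CCC[C@@H]3OC(=O)[C@@]1(C)[C@]23C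
F7 | step 13 | trans-decalin C11 pivalate (C5 α-H) with C4 β-OTBS | C[C@H]1CC[C@H]2[C@@H](O[Si](C)(C)C(C)(C)C)CCC[C@]2(C)[C@]1(C)COC(=O)C(C)(C)C
F8 | step 20 | C4 tertiary alcohol bearing CH2SiMe3 (β-hydroxysilane) of the tetramethoxyarene | C[C@H]1CC[C@H]2C(O)(C[Si](C)(C)C)CCC[C@]2(C)[C@]1(C)Cc1c(OC)c(OC)cc(OC)c1OC
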